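The flavanone is cut at C2–C1', and ring C (O1, C2, C3, C4, C4a, C8a) is never closed as a six-membered ring. It grows out of the furanone ring of 4,6-dihydroxycoumaran-3-one. Silylation and methylene transfer give a racemic cyclopropa[b]benzofuran whose shared C–C bond carries O1 at one end and a siloxy group plus electron-rich ring A at the other. One-electron oxidation breaks exactly this bond, and a chiral nickel catalyst arylates the O1-stabilised C2 radical with the iodinated ring B of an 8-arylapigenin. One operation thus expands the ring, joins both halves and sets C2 from a racemate.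

Key step: step 9

Remark: rings A, C, B and plain or primed locants belong to the flavanone half, rings D, F, E and double-primed locants to the flavone half. The C5'–C8'' axis is assumed to rotate freely, since the target SMILES names no axial configuration.

Step 1
Reactants: 1 apigenin
Product: 2 5,7,4'-tris(methoxymethoxy)flavone
Conditions: NaH, MOMCl, DMF, 0 °C to rt
Reagents that add atoms: chloromethyl methyl ether (MOMCl), COCCl
Why: Williamson ether synthesis, in which sodium hydride also deprotonates the hydrogen-bonded 5-OH, so all three phenols should be capped as acetals that survive base and metal catalysis and fall off with acid at the end.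

Step 2
Reactants: 2 5,7,4'-tris(methoxymethoxy)flavone
Product: 3 8-iodo-5,7,4'-tris(methoxymethoxy)flavone
Conditions: NIS, DMF, 60 °C, dark
Reagents that add atoms: N-iodosuccinimide (NIS), O=C1CCC(=O)N1I
Why: Electrophilic aromatic iodination, in which ring D is the most electron-rich ring and C8 (next to the ring oxygen) is less crowded than C6, which lies between two MOM ethers.

Step 3
Reactants: 4 catechol
Product: 5 1,2-bis(methoxymethoxy)benzene
Conditions: NaH, MOMCl, DMF, 0 °C to rt
Reagents that add atoms: chloromethyl methyl ether (MOMCl), COCCl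
Why: Williamson ether synthesis, giving MOM groups that protect the catechol and later direct the lithiation.

Step 4
Reactants: 5 1,2-bis(methoxymethoxy)benzene
Product: 7 2-[2,3-bis(methoxymethoxy)phenyl]-4,4,5,5-tetramethyl-1,3,2-dioxaborolane, via aryllithium 6 (not isolated)
Conditions: n-BuLi, TMEDA, THF, 0 °C; then iPrOBpin, −78 °C to rt
Reagents that add atoms: n-butyllithium, [Li]CCCC (lithium of 6); 2-isopropoxy-4,4,5,5-tetramethyl-1,3,2-dioxaborolane (iPrOBpin), CC(C)OB1OC(C)(C)C(C)(C)O1
Why: Directed ortho-metalation, in which the acetal oxygens guide n-BuLi to the carbon next to a MOM ether and the aryllithium is trapped by the borate ester.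

Step 5
Reactants: 3 8-iodo-5,7,4'-tris(methoxymethoxy)flavone; 7 2-[2,3-bis(methoxymethoxy)phenyl]-4,4,5,5-tetramethyl-1,3,2-dioxaborolane
Product: 8 8-[2,3-bis(methoxymethoxy)phenyl]-5,7,4'-tris(methoxymethoxy)flavone
Conditions: Pd(OAc)2, SPhos, K3PO4, toluene/H2O, 90 °C
Reagents that add atoms: none
Why: Suzuki–Miyaura coupling, with the bulky electron-rich biarylphosphine chosen for the tri-ortho-substituted C8''–C5' bond, while MOM ethers and the flavone are inert to aqueous phosphate.

Step 6
Reactants: 8 8-[2,3-bis(methoxymethoxy)phenyl]-5,7,4'-tris(methoxymethoxy)flavone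
Product: 10 8-[5-iodo-2,3-bis(methoxymethoxy)phenyl]-5,7,4'-tris(methoxymethoxy)flavone, via arylboronate 9 (not isolated)
Conditions: [Ir(OMe)(cod)]2, dtbpy, B2pin2, THF, 80 °C; evaporate; then CuI, 1,10-phenanthroline, KI, MeOH/H2O, air, 80 °C
Reagents that add atoms: bis(pinacolato)diboron, CC1(C)OB(OC1(C)C)B1OC(C)(C)C(C)(C)O1 (boryl group of 9); potassium iodide, [K+].[I-]
Why: Sterically governed iridium-catalysed C–H borylation takes the only C–H of 8 without an ortho neighbour (the later C1'), and copper-catalysed aerobic iododeboronation then puts iodine on the same carbon under near-neutral conditions that spare the acetals.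

Step 7
Reactants: 11 4,6-dihydroxybenzofuran-3(2H)-one
Product: 12 3,4,6-tris(tert-butyldimethylsilyloxy)benzofuran
Conditions: TBSOTf, Et3N, CH2Cl2, 0 °C to rt
Reagents that add atoms: tert-butyldimethylsilyl triflate (TBSOTf), CC(C)(C)[Si](C)(C)OS(=O)(=O)C(F)(F)F
Why: Silyl triflate and amine silylate both phenols and trap the ketone as its enol (soft enolisation), here the aromatic 3-siloxybenzofuran, so protection and activation cost one step.

Step 8
Reactants: 12 3,4,6-tris(tert-butyldimethylsilyloxy)benzofuran
Product: 13 rac-4,6,6b-tris(tert-butyldimethylsilyloxy)-1a,6b-dihydro-1H-cyclopropa[b]benzofuran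
Conditions: Et2Zn, CH2I2, CH2Cl2, 0 °C to rt; pyridine, aq. NaHCO3 work-up
Reagents that add atoms: diiodomethane, ICI
Why: Simmons–Smith cyclopropanation (Furukawa variant) of a silyl enol ether, in which the electrophilic zinc carbenoid attacks the weakly aromatic C2=C3 bond with its two oxygen donors and the concerted syn transfer can only give the cis-fused racemate.

Step 9
Reactants: 10 8-[5-iodo-2,3-bis(methoxymethoxy)phenyl]-5,7,4'-tris(methoxymethoxy)flavone; 13 rac-4,6,6b-tris(tert-butyldimethylsilyloxy)-1a,6b-dihydro-1H-cyclopropa[b]benzofuran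
Product: 15 (2S)-5,7-bis(tert-butyldimethylsilyloxy)-2-{3,4-bis(methoxymethoxy)-5-[5,7,4'-tris(methoxymethoxy)flavon-8-yl]phenyl}chroman-4-one, via 4-oxochroman-2-yl radical 14 (not isolated)
Conditions: 13 (1.5 equiv), 4CzIPN (2 mol %), NiBr2(dme) (10 mol %), iPr-BiIM (chiral 2,2'-biimidazoline, 12 mol %, the enantiomer that delivers (2S)-15), 2,6-lutidine, H2O (2 equiv), acetone, blue LED (450 nm), 10 °C
Reagents that add atoms: none
Why: Proposed new method: the excited photocatalyst takes one electron from 13, water removes the silyl group from the radical cation, and the strained C1a–C6b bond, weakened by O1 at one end and by the oxygen and ring A at the other, breaks to give radical 14; zerovalent nickel inserts into the C–I bond of 10, the divalent arylnickel captures 14, reductive elimination from trivalent nickel forms C2–C1', and the reduced photocatalyst returns monovalent nickel to the zerovalent state, so the step is redox-neutral. The closest known reaction types are the oxidative ring expansion of bicyclic cyclopropyl silyl ethers to beta-keto radicals (FeCl3 or photoinduced electron transfer), the photoredox/nickel ring-opening arylation of cyclopropanols, and the nickel-catalysed enantioselective arylation of cyclic alpha-oxy radicals; their merger in one step is new. No ring is closed: ring C arises because the bond shared by the five- and the three-membered ring of the 2-oxabicyclo[3.1.0]hexane is cut, so that the cyclopropane CH2 is taken up as C3 (five to six atoms). Both enantiomers of 13 end in the same planar radical, and C2 is set only by the chiral biimidazoline on nickel, which must deliver the aryl group to the Re face of C2 (the sense of induction is to be established on the first run). The step needs endocyclic instead of exocyclic cleavage, secured by the O1-stabilised secondary radical against a primary one (the two interconvert through the cyclopropyloxy radical as in a Dowd–Beckwith shift, so the more stable one is drained), and it needs oxidation of 13 before the electron-rich rings of 10 and 15, secured because only the radical cation of 13 has an irreversible, strain-releasing exit. The flavone enone of 10 meets no nucleophile or hydride and should stay untouched.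

Step 10
Reactants: 15 (2S)-5,7-bis(tert-butyldimethylsilyloxy)-2-{3,4-bis(methoxymethoxy)-5-[5,7,4'-tris(methoxymethoxy)flavon-8-yl]phenyl}chroman-4-one
Product: 16 target CNP0204144.1
Conditions: HCl (3 M in MeOH), THF/MeOH, 45 °C, argon; acidic reversed-phase purification
Reagents that add atoms: none
Why: Acid-catalysed acetal exchange and solvolysis of the aryl silyl ethers in methanol free all seven phenols, and C2 should keep its configuration because ring opening to the chalcone and quinone methide formation need base.

Compound list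
1 | apigenin | O=c1cc(-c2ccc(O)cc2)oc2cc(O)cc(O)c12 | starting material
2 | 5,7,4'-tris(methoxymethoxy)flavone | O=c1cc(-c2ccc(OCOC)cc2)oc2cc(OCOC)cc(OCOC)c12 | intermediate
3 | 8-iodo-5,7,4'-tris(methoxymethoxy)flavone | O=c1cc(-c2ccc(OCOC)cc2)oc2c(I)c(OCOC)cc(OCOC)c12 | intermediate
4 | catechol | Oc1ccccc1O | starting material
5 | 1,2-bis(methoxymethoxy)benzene | COCOc1ccccc1OCOC | intermediate
6 | 2,3-bis(methoxymethoxy)phenyllithium | [Li]c1cccc(OCOC)c1OCOC | intermediate
7 | 2-[2,3-bis(methoxymethoxy)phenyl]-4,4,5,5-tetramethyl-1,3,2-dioxaborolane | CC1(C)OB(OC1(C)C)c1cccc(OCOC)c1OCOC | intermediate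
8 | 8-[2,3-bis(methoxymethoxy)phenyl]-5,7,4'-tris(methoxymethoxy)flavone | O=c1cc(-c2ccc(OCOC)cc2)oc2c(-c3cccc(OCOC)c3OCOC)c(OCOC)cc(OCOC)c12 | intermediate
9 | 8-[2,3-bis(methoxymethoxy)-5-(4,4,5,5-tetramethyl-1,3,2-dioxaborolan-2-yl)phenyl]-5,7,4'-tris(methoxymethoxy)flavone | O=c1cc(-c2ccc(OCOC)cc2)oc2c(-c3cc(B4OC(C)(C)C(C)(C)O4)cc(OCOC)c3OCOC)c(OCOC)cc(OCOC)c12 | intermediate
10 | 8-[5-iodo-2,3-bis(methoxymethoxy)phenyl]-5,7,4'-tris(methoxymethoxy)flavone | O=c1cc(-c2ccc(OCOC)cc2)oc2c(-c3cc(I)cc(OCOC)c3OCOC)c(OCOC)cc(OCOC)c12 | intermediate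
11 | 4,6-dihydroxybenzofuran-3(2H)-one | O=C1COc2cc(O)cc(O)c21 | starting material
12 | 3,4,6-tris(tert-butyldimethylsilyloxy)benzofuran | CC(C)(C)[Si](C)(C)Oc1coc2cc(O[Si](C)(C)C(C)(C)C)cc(O[Si](C)(C)C(C)(C)C)c12 | intermediate
13 | rac-4,6,6b-tris(tert-butyldimethylsilyloxy)-1a,6b-dihydro-1H-cyclopropa[b]benzofuran (cis-fused, racemic) | CC(C)(C)[Si](C)(C)OC12CC1Oc1cc(O[Si](C)(C)C(C)(C)C)cc(O[Si](C)(C)C(C)(C)C)c12 | intermediate
14 | 5,7-bis(tert-butyldimethylsilyloxy)-4-oxochroman-2-yl radical | O=C1C[CH]Oc2cc(O[Si](C)(C)C(C)(C)C)cc(O[Si](C)(C)C(C)(C)C)c21 | intermediate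
15 | (2S)-5,7-bis(tert-butyldimethylsilyloxy)-2-{3,4-bis(methoxymethoxy)-5-[5,7,4'-tris(methoxymethoxy)flavon-8-yl]phenyl}chroman-4-one | O=C1C[C@@H](c2cc(OCOC)c(OCOC)c(-c3c(OCOC)cc(OCOC)c4c(=O)cc(-c5ccc(OCOC)cc5)oc34)c2)Oc2cc(O[Si](C)(C)C(C)(C)C)cc(O[Si](C)(C)C(C)(C)C)c21 | intermediate
16 | (2S)-2-{3,4-dihydroxy-5-[5,7-dihydroxy-2-(4-hydroxyphenyl)-4-oxo-4H-chromen-8-yl]phenyl}-5,7-dihydroxychroman-4-one (CNP0204144.1) | O=C1C[C@@H](c2cc(O)c(O)c(-c3c(O)cc(O)c4c(=O)cc(-c5ccc(O)cc5)oc34)c2)Oc2cc(O)cc(O)c21 | target

Total step count: 10. Longest linear sequence: 6 steps (1, 2, 5, 6, 9, 10).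

Steps most likely to fail

Step 9 (bears the label). The radical may be over-oxidised before nickel captures it, the alkylnickel may undergo beta-hydride elimination, the cyclopropane may open exocyclically, or facial selectivity at nickel may be poor. The fallback uses known chemistry and keeps the five-to-six ring growth. It sets out from 13 and from 9, which is isolated after the first half of step 6, and it comes back at 15.
- Compound 13 is treated with FeCl3 in DMF (Saegusa ring expansion). This should give 2-chloro-5,7-bis(tert-butyldimethylsilyloxy)chroman-4-one F1.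
- Et3N removes HCl to give 5,7-bis(tert-butyldimethylsilyloxy)-4H-chromen-4-one F2.
- Compound 9 is cleaved with NaIO4/NH4OAc in acetone/water to {3,4-bis(methoxymethoxy)-5-[5,7,4'-tris(methoxymethoxy)flavon-8-yl]phenyl}boronic acid F3.
- Base-free rhodium-catalysed asymmetric 1,4-addition of F3 to an excess of F2 then gives 15. The catalyst is [Rh(OH)(cod)]2 with the MeO-F12-BIPHEP enantiomer that attacks the Re face of C2, in CH2Cl2/H2O at rt. The 2-aryl-substituted flavone enone is too hindered to compete.

Step 6. Borylation may stray to the C–H bonds of ring E next to the MOM ether, or ring D may be iodinated electrophilically during the halogenation. The fallback installs the halogen before the biaryl bond. It sets out from 3 and comes back at 15.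
- 5-Bromosalicylaldehyde (commercial) is iodinated ortho to the phenol with NIS to 5-bromo-2-hydroxy-3-iodobenzaldehyde F4.
- Dakin oxidation (H2O2, NaOH) gives 5-bromo-3-iodobenzene-1,2-diol F5.
- NaH/MOMCl gives 5-bromo-1-iodo-2,3-bis(methoxymethoxy)benzene F6.
- Compound 3 is converted by Miyaura borylation (PdCl2(dppf), B2pin2, KOAc, dioxane) into 5,7,4'-tris(methoxymethoxy)-8-(4,4,5,5-tetramethyl-1,3,2-dioxaborolan-2-yl)flavone F7.
- Iodide-selective Suzuki–Miyaura coupling of F6 and F7 gives 8-[5-bromo-2,3-bis(methoxymethoxy)phenyl]-5,7,4'-tris(methoxymethoxy)flavone F8, which takes the place of 10 in step 9.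

Step 8. The zinc carbenoid may react sluggishly with the crowded heteroaromatic double bond, or the zinc iodide formed may open the doubly oxygenated cyclopropane. The fallback replaces methylene transfer by a halocarbene ring expansion. It sets out from 12 and comes back at 15.
- Compound 12 is heated with sodium trichloroacetate in DME, which releases dichlorocarbene without base.
- The adduct 1,1-dichloro-4,6,6b-tris(tert-butyldimethylsilyloxy)-1a,6b-dihydro-1H-cyclopropa[b]benzofuran F9 should open by the cyclopropyl-to-allyl cation electrocyclic process. It loses the silyl group and gives 3-chloro-5,7-bis(tert-butyldimethylsilyloxy)-4H-chromen-4-one F10.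
- Hydrodechlorination with Pd(PPh3)4/HCO2Na gives the chromone F2.
- F2 is arylated with the boronic acid F3 under the rhodium conditions given above to reach 15.

Further compounds
F1 | step 9 | 2-chloro-5,7-bis(tert-butyldimethylsilyloxy)chroman-4-one | O=C1CC(Cl)Oc2cc(O[Si](C)(C)C(C)(C)C)cc(O[Si](C)(C)C(C)(C)C)c21
F2 | step 9 | 5,7-bis(tert-butyldimethylsilyloxy)-4H-chromen-4-one | O=c1ccoc2cc(O[Si](C)(C)C(C)(C)C)cc(O[Si](C)(C)C(C)(C)C)c12
F3 | step 9 | {3,4-bis(methoxymethoxy)-5-[5,7,4'-tris(methoxymethoxy)flavon-8-yl]phenyl}boronic acid | O=c1cc(-c2ccc(OCOC)cc2)oc2c(-c3cc(B(O)O)cc(OCOC)c3OCOC)c(OCOC)cc(OCOC)c12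
F4 | step 6 | 5-bromo-2-hydroxy-3-iodobenzaldehyde | O=Cc1cc(Br)cc(I)c1O
F5 | step 6 | 5-bromo-3-iodobenzene-1,2-diol | Oc1cc(Br)cc(I)c1O
F6 | step 6 | 5-bromo-1-iodo-2,3-bis(methoxymethoxy)benzene | COCOc1cc(Br)cc(I)c1OCOC
F7 | step 6 | 5,7,4'-tris(methoxymethoxy)-8-(4,4,5,5-tetramethyl-1,3,2-dioxaborolan-2-yl)flavone | O=c1cc(-c2ccc(OCOC)cc2)oc2c(B3OC(C)(C)C(C)(C)O3)c(OCOC)cc(OCOC)c12
F8 | step 6 | 8-[5-bromo-2,3-bis(methoxymethoxy)phenyl]-5,7,4'-tris(methoxymethoxy)flavone | O=c1cc(-c2ccc(OCOC)cc2)oc2c(-c3cc(Br)cc(OCOC)c3OCOC)c(OCOC)cc(OCOC)c12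
F9 | step 8 | 1,1-dichloro-4,6,6b-tris(tert-butyldimethylsilyloxy)-1a,6b-dihydro-1H-cyclopropa[b]benzofuran | CC(C)(C)[Si](C)(C)OC12C(Cl)(Cl)C1Oc1cc(O[Si](C)(C)C(C)(C)C)cc(O[Si](C)(C)C(C)(C)C)c12
F10 | step 8 | 3-chloro-5,7-bis(tert-butyldimethylsilyloxy)-4H-chromen-4-one | O=c1c(Cl)coc2cc(O[Si](C)(C)C(C)(C)C)cc(O[Si](C)(C)C(C)(C)C)c12
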